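**Retrosynthetic overview**
1. Target 16 ⇒ aryl silyl ether 15 ⇒ 2-aryloxy allylic alcohol 11 by anti-selective hydroboration–oxidation; C8–H and C9–OH arrive together and C8 is set from C7.
2. 11 ⇒ C7–C8 bond: a 1-(aryloxy)vinyl metal (masked acyl anion at C8, from α-metalation of aryl vinyl ether 8) adds to aldehyde 3; a catalytic enantioselective addition sets C7.
3. 8 ⇒ ethyl sinapate 5 (O-vinylation, ester reduction) ⇒ syringaldehyde 1 + ylide 4; 3 ⇒ 1 + TIPSCl.
4. No ring is formed: both benzene rings are bought as syringaldehyde.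

Assumption: the drawn descriptors are read as the erythro (7S,8R) isomer, i.e. (1S,2R) in propane-1,3-diol numbering; C7/C8/C9 denote the glycerol chain throughout.

**Route**

Step 1
Reactants: 1 syringaldehyde (4-hydroxy-3,5-dimethoxybenzaldehyde); 2 chlorotriisopropylsilane
Product: 3 3,5-dimethoxy-4-(triisopropylsilyloxy)benzaldehyde
Conditions: NaH (1.1 equiv), THF/DMF, 0 °C; then 2 (1.1 equiv), rt
Reagents that add atoms: chlorotriisopropylsilane (2), CC(C)[Si](Cl)(C(C)C)C(C)C
Why: O-silylation of the sodium phenoxide; the aryl TIPS ether tolerates organozinc reagents, 9-BBN and buffered peroxide and leaves with fluoride at the end.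

Step 2
Reactants: 1 syringaldehyde; 4 ethyl (triphenylphosphoranylidene)acetate
Product: 5 ethyl (2E)-3-(4-hydroxy-3,5-dimethoxyphenyl)prop-2-enoate (ethyl sinapate)
Conditions: 4 (1.3 equiv), toluene, 90 °C
Reagents that add atoms: ethyl (triphenylphosphoranylidene)acetate (4), CCOC(=O)C=P(c1ccccc1)(c1ccccc1)c1ccccc1
Why: Wittig olefination with a stabilised ylide, which is E-selective and tolerates the free phenol.

Step 3
Reactants: 5 ethyl sinapate; 6 vinyl acetate
Product: 7 ethyl (2E)-3-[3,5-dimethoxy-4-(vinyloxy)phenyl]prop-2-enoate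
Conditions: [Ir(cod)Cl]2 (2 mol %), Na2CO3 (0.6 equiv), 6 (3 equiv), toluene, 100 °C
Reagents that add atoms: vinyl acetate (6), CC(=O)OC=C
Why: Iridium-catalysed transfer vinylation of a phenol (Ishii type: Ir–aryloxide adds to vinyl acetate, then β-acetate elimination), with carbonate taking up the acetic acid; the enoate is inert.

Step 4
Reactants: 7 ethyl (2E)-3-[3,5-dimethoxy-4-(vinyloxy)phenyl]prop-2-enoate
Product: 8 (2E)-3-[3,5-dimethoxy-4-(vinyloxy)phenyl]prop-2-en-1-ol
Conditions: DIBAL-H (2.3 equiv), CH2Cl2, −78 → −40 °C; aq. Rochelle salt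
Reagents that add atoms: none
Why: 1,2-reduction of the enoate by DIBAL-H gives the (E)-allylic alcohol; the aryl vinyl ether is untouched by hydride and by the neutral work-up.

Step 5
Reactants: 8 (2E)-3-[3,5-dimethoxy-4-(vinyloxy)phenyl]prop-2-en-1-ol (1.2 equiv); 3 3,5-dimethoxy-4-(triisopropylsilyloxy)benzaldehyde (1.0 equiv)
Product: 11 (1S)-1-[3,5-dimethoxy-4-(triisopropylsilyloxy)phenyl]-2-{4-[(1E)-3-hydroxyprop-1-enyl]-2,6-dimethoxyphenoxy}prop-2-en-1-ol, via dilithio species 9 (not isolated), via bis(ethylzinc) species 10 (not isolated)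
Conditions: n-BuLi (1.0 equiv), THF, −78 °C; t-BuLi (1.15 equiv), −78 → −50 °C; EtZnCl (2.2 equiv, stock solution), −78 → 0 °C; TEEDA (2.2 equiv), dilute with toluene; (+)-MIB (10 mol %), then 3, −20 → 0 °C; pH 7 buffer; Et3N-deactivated silica
Reagents that add atoms: none
Why: Proposed new method: α-lithiation of a vinyl ether is the classical entry to a masked acyl anion (cf. 1-ethoxyvinyllithium), here helped by chelation from the two flanking OMe groups while the allylic alcohol is shielded as its lithium alkoxide (no acidic allylic C–H, unlike a silyl ether); Li→Zn exchange gives an ethyl(alkenyl)zinc whose sp2 carbon transfers in preference to ethyl, and the amino-alkoxide–zinc bimetallic (Noyori-type) transition state of (+)-MIB is expected to deliver it to the Re face of 3, which is (S) at C7 because the 1-aryloxyvinyl group outranks the aryl group; the closest known reaction types are the Oppolzer/Walsh amino-alcohol-catalysed enantioselective additions of alkenyl(alkyl)zincs to aldehydes and the MIB/TEEDA protocol for organozincs made from organolithiums, neither yet shown for a 1-alkoxyvinyl group.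

Step 6
Reactants: 11 (S)-allylic alcohol; 12 9-borabicyclo[3.3.1]nonane (9-BBN); 13 hydrogen peroxide
Product: 15 (1S,2R)-1-[3,5-dimethoxy-4-(triisopropylsilyloxy)phenyl]-2-{4-[(1E)-3-hydroxyprop-1-enyl]-2,6-dimethoxyphenoxy}propane-1,3-diol, via tris(9-BBN) adduct 14 (not isolated)
Conditions: 12 (3.3 equiv), THF, 0 °C → rt; then 30% H2O2, aq. NaOAc/NaHCO3 buffer (pH ≈ 8), 0 °C → rt
Reagents that add atoms: hydrogen peroxide (13), OO
Why: Substrate-controlled hydroboration–oxidation of a 1,1-disubstituted alkene next to a carbinol centre (Still–Barrish/Houk model: C7–H inside, aryl anti to the incoming 9-BBN, C7–O outside) puts H on C8 so that 7-O and 8-OAr end up anti (erythro, 8R from 7S); boron goes to terminal C9 for steric and enol-ether electronic reasons, the two hydroxyls are first converted to borinates, 9-BBN reacts far faster with the terminal alkene than with the trans-cinnamyl alkene, and oxidation proceeds with retention.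

Step 7
Reactants: 15 TIPS ether of the target
Product: 16 (1S,2R)-1-(4-hydroxy-3,5-dimethoxyphenyl)-2-{4-[(1E)-3-hydroxyprop-1-enyl]-2,6-dimethoxyphenoxy}propane-1,3-diol (target)
Conditions: TBAF (1.2 equiv), AcOH (1.2 equiv), THF, 0 °C
Reagents that add atoms: none
Why: Fluoride cleavage of the aryl silyl ether; acetic acid buffering keeps the freed p-hydroxybenzyl alcohol away from both strong base and acid, so C7 does not epimerise.

**Compound list**
1 | syringaldehyde (4-hydroxy-3,5-dimethoxybenzaldehyde) | COc1cc(C=O)cc(OC)c1O | starting material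
2 | chlorotriisopropylsilane | CC(C)[Si](Cl)(C(C)C)C(C)C | starting material
3 | 3,5-dimethoxy-4-(triisopropylsilyloxy)benzaldehyde | COc1cc(C=O)cc(OC)c1O[Si](C(C)C)(C(C)C)C(C)C | intermediate
4 | ethyl (triphenylphosphoranylidene)acetate | CCOC(=O)C=P(c1ccccc1)(c1ccccc1)c1ccccc1 | starting material
5 | ethyl (2E)-3-(4-hydroxy-3,5-dimethoxyphenyl)prop-2-enoate | CCOC(=O)/C=C/c1cc(OC)c(O)c(OC)c1 | intermediate
6 | vinyl acetate | CC(=O)OC=C | starting material
7 | ethyl (2E)-3-[3,5-dimethoxy-4-(vinyloxy)phenyl]prop-2-enoate | CCOC(=O)/C=C/c1cc(OC)c(OC=C)c(OC)c1 | intermediate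
8 | (2E)-3-[3,5-dimethoxy-4-(vinyloxy)phenyl]prop-2-en-1-ol | OC/C=C/c1cc(OC)c(OC=C)c(OC)c1 | intermediate
9 | lithium (2E)-3-[4-(1-lithiovinyloxy)-3,5-dimethoxyphenyl]prop-2-en-1-olate (not isolated) | [Li]OC/C=C/c1cc(OC)c(OC(=C)[Li])c(OC)c1 | intermediate
10 | ethylzinc alkoxide / ethyl[1-(aryloxy)vinyl]zinc derived from 9 (not isolated) | CC[Zn]OC/C=C/c1cc(OC)c(OC(=C)[Zn]CC)c(OC)c1 | intermediate
11 | (1S)-1-[3,5-dimethoxy-4-(triisopropylsilyloxy)phenyl]-2-{4-[(1E)-3-hydroxyprop-1-enyl]-2,6-dimethoxyphenoxy}prop-2-en-1-ol | COc1cc([C@H](O)C(=C)Oc2c(OC)cc(/C=C/CO)cc2OC)cc(OC)c1O[Si](C(C)C)(C(C)C)C(C)C | intermediate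
12 | 9-borabicyclo[3.3.1]nonane (9-BBN) | B1C2CCCC1CCC2 | starting material
13 | hydrogen peroxide | OO | starting material
14 | tris(9-BBN) adduct of 11: C9–B alkylborane, C7 and cinnamyl O-borinates (not isolated) | COc1cc([C@H](OB3C4CCCC3CCC4)[C@@H](CB3C4CCCC3CCC4)Oc2c(OC)cc(/C=C/COB3C4CCCC3CCC4)cc2OC)cc(OC)c1O[Si](C(C)C)(C(C)C)C(C)C | intermediate
15 | (1S,2R)-1-[3,5-dimethoxy-4-(triisopropylsilyloxy)phenyl]-2-{4-[(1E)-3-hydroxyprop-1-enyl]-2,6-dimethoxyphenoxy}propane-1,3-diol | COc1cc([C@H](O)[C@@H](CO)Oc2c(OC)cc(/C=C/CO)cc2OC)cc(OC)c1O[Si](C(C)C)(C(C)C)C(C)C | intermediate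
16 | (1S,2R)-1-(4-hydroxy-3,5-dimethoxyphenyl)-2-{4-[(1E)-3-hydroxyprop-1-enyl]-2,6-dimethoxyphenoxy}propane-1,3-diol | COc1cc([C@H](O)[C@@H](CO)Oc2c(OC)cc(/C=C/CO)cc2OC)cc(OC)c1O | target

**Count**
Total steps: 7. Longest linear sequence: 6 (steps 2 → 3 → 4 → 5 → 6 → 7); step 1 is a one-step branch.

**Steps most likely to fail, with fallbacks**

Step 5 is the riskiest. The site of lithiation (vinyl α-H against ring C–H or addition to the styrene), the stability of the 1-lithiovinyl aryl ether, and the level and sense of enantioselectivity of the zinc addition are all unproven. If the sense turns out opposite, (−)-MIB is used instead. The fallback sets out from 8 and 3 and comes back to the route at 11; it keeps the same C7–C8 construction but takes enantiocontrol out of it. The dilithio species 9 is added directly to 3 in THF at −78 °C, without zinc or ligand, to give racemic 1-[3,5-dimethoxy-4-(triisopropylsilyloxy)phenyl]-2-{4-[(1E)-3-hydroxyprop-1-enyl]-2,6-dimethoxyphenoxy}prop-2-en-1-ol F1. The primary allylic hydroxyl is acetylated selectively (Ac2O 1.05 equiv, 2,4,6-collidine, CH2Cl2, −40 °C) to the racemic cinnamyl monoacetate F2, so that only the secondary carbinol remains a substrate for titanium. Sharpless kinetic resolution (Ti(OiPr)4, D-(−)-DIPT, t-BuOOH, 4 Å sieves, CH2Cl2, −20 °C, about 55% conversion) epoxidises and destroys the (R)-carbinol and leaves the (S)-configured monoacetate F3. DIBAL-H at −78 °C removes the acetate and returns 11.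

Step 6 is the second risk. The anti preference is extrapolated from 2-alkyl to 2-aryloxy allylic alcohols, the β-aryloxy alkylborane could eliminate, and excess 9-BBN could touch the cinnamyl alkene. The fallback sets out from 11 and comes back at 16; it replaces the O-borinate by a bulky silyl ether, the substrate class for which the Still–Barrish anti preference was established, and merges all deprotections. TBSOTf/2,6-lutidine (CH2Cl2, −78 °C) gives the bis-TBS ether F4. 9-BBN (1.5 equiv, THF, rt) followed by buffered H2O2 gives, through the B-alkyl-9-BBN adduct F5, the primary alcohol (1S,2R)-tris-silyl ether F6. TBAF/AcOH then removes all three silyl groups to give 16.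

Step 3 is the third risk: the di-ortho-substituted phenol may vinylate slowly, and Ir–H species may touch the enoate. The fallback sets out from 1 and comes back at 7; it builds the vinyl ether by alkylation and elimination before the olefination. Syringaldehyde 1 is alkylated with excess 1,2-dibromoethane (K2CO3, DMF, 60 °C) to 4-(2-bromoethoxy)-3,5-dimethoxybenzaldehyde F7. E2 elimination with KOtBu (DMSO/THF, rt) gives 3,5-dimethoxy-4-(vinyloxy)benzaldehyde F8. Wittig olefination with 4 (toluene, 90 °C) then gives 7.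

**Further compounds**
F1 | step 5 | rac-1-[3,5-dimethoxy-4-(triisopropylsilyloxy)phenyl]-2-{4-[(1E)-3-hydroxyprop-1-enyl]-2,6-dimethoxyphenoxy}prop-2-en-1-ol | COc1cc(C(O)C(=C)Oc2c(OC)cc(/C=C/CO)cc2OC)cc(OC)c1O[Si](C(C)C)(C(C)C)C(C)C
F2 | step 5 | rac-(2E)-3-[4-({3-[3,5-dimethoxy-4-(triisopropylsilyloxy)phenyl]-3-hydroxyprop-1-en-2-yl}oxy)-3,5-dimethoxyphenyl]prop-2-enyl acetate | COc1cc(C(O)C(=C)Oc2c(OC)cc(/C=C/COC(C)=O)cc2OC)cc(OC)c1O[Si](C(C)C)(C(C)C)C(C)C
F3 | step 5 | (S)-carbinol enantiomer of the monoacetate F2 | COc1cc([C@H](O)C(=C)Oc2c(OC)cc(/C=C/COC(C)=O)cc2OC)cc(OC)c1O[Si](C(C)C)(C(C)C)C(C)C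
F4 | step 6 | bis(tert-butyldimethylsilyl) ether of 11 (C7–OTBS and cinnamyl OTBS) | COc1cc([C@H](O[Si](C)(C)C(C)(C)C)C(=C)Oc2c(OC)cc(/C=C/CO[Si](C)(C)C(C)(C)C)cc2OC)cc(OC)c1O[Si](C(C)C)(C(C)C)C(C)C
F5 | step 6 | C9 B-alkyl-9-BBN adduct of F4 (not isolated) | COc1cc([C@H](O[Si](C)(C)C(C)(C)C)[C@@H](CB3C4CCCC3CCC4)Oc2c(OC)cc(/C=C/CO[Si](C)(C)C(C)(C)C)cc2OC)cc(OC)c1O[Si](C(C)C)(C(C)C)C(C)C
F6 | step 6 | (2R,3S)-3-(tert-butyldimethylsilyloxy)-2-{4-[(1E)-3-(tert-butyldimethylsilyloxy)prop-1-enyl]-2,6-dimethoxyphenoxy}-3-[3,5-dimethoxy-4-(triisopropylsilyloxy)phenyl]propan-1-ol | COc1cc([C@H](O[Si](C)(C)C(C)(C)C)[C@@H](CO)Oc2c(OC)cc(/C=C/CO[Si](C)(C)C(C)(C)C)cc2OC)cc(OC)c1O[Si](C(C)C)(C(C)C)C(C)C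
F7 | step 3 | 4-(2-bromoethoxy)-3,5-dimethoxybenzaldehyde | COc1cc(C=O)cc(OC)c1OCCBr
F8 | step 3 | 3,5-dimethoxy-4-(vinyloxy)benzaldehyde | COc1cc(C=O)cc(OC)c1OC=C
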